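**Retrosynthetic overview**

1. Target ⇐ Schenck ene reaction on a prenyl ketone side chain (hydroperoxide last) ⇐ allylboration, cross-metathesis and oxidation on an enal ⇐ tigloylation of an α'-hydroxy epoxy ketone.
2. α'-Hydroxy epoxy ketone ⇐ enolate hydroxylation of the cis-epoxy ketone ⇐ Luche reduction, hydroxyl-directed epoxidation and re-oxidation of a 5-substituted 2-methylcyclohex-2-enone.
3. The cyclohexenone ring (C1 to C6) is not closed by cyclization: it is made from the five-membered ring of a cyclopentene silyl enol ether by one-carbon ring expansion with chloro(methyl)carbenoid, which inserts C2 and its methyl group between the carbonyl carbon C1 and the old enol carbon (new C3).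
4. Enabling feature: the regiodefined O–C1=C2 silyl enol ether in the five-membered ring; its oxygen donor steers the carbene to that bond and then drives cleavage of the shared C1–C5 bond of the 6-chloro-6-methylbicyclo[3.1.0]hexane.
5. Silyl enol ether ⇐ 1,4-hydrosilylation of a 4-alkenylcyclopent-2-enone ⇐ trans cuprate addition of an acrolein α-anion equivalent to (S)-4-silyloxycyclopent-2-enone, then β-elimination; ring order: cyclopentane (purchased), cyclohexenone (by expansion), oxirane.

Key step: step 4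

Assumption (chemistry): the ester is the E-configured 2-methylbut-2-enoate (tiglate) drawn in the SMILES, and the carbinol epimers formed in step 11 are carried together because step 13 removes that centre.

**Route**

Step 1
Reactants: 1 (S)-4-[(tert-butyldimethylsilyl)oxy]cyclopent-2-en-1-one; 2 2-bromo-3,3-diethoxyprop-1-ene
Product: 5 (3R,4S)-4-[(tert-butyldimethylsilyl)oxy]-3-(3,3-diethoxyprop-1-en-2-yl)cyclopentan-1-one, via alkenyllithium 3 (not isolated), via lithium dialkenylcuprate 4 (not isolated)
Conditions: 2 (2.2 equiv), t-BuLi (4.4 equiv), Et2O, −78 °C; CuBr·SMe2 (1.1 equiv), −78 → −40 °C; then 1, −78 °C; NH4Cl/NH3 (aq)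
Reagents that add atoms: none
Why: Conjugate addition of a lithium dialkenylcuprate to a 4-silyloxycyclopentenone should take place on the enone face opposite the C4 silyloxy group, so the new C3 stereocenter is set trans to C4 by substrate control, and the enolate formed lies on the side away from the silyloxy carbon and cannot expel it before the quench.

Step 2
Reactants: 5 (3R,4S)-4-[(tert-butyldimethylsilyl)oxy]-3-(3,3-diethoxyprop-1-en-2-yl)cyclopentan-1-one
Product: 6 (S)-4-(3,3-diethoxyprop-1-en-2-yl)cyclopent-2-en-1-one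
Conditions: DBU (1.2 equiv), CH2Cl2, −20 → 0 °C, 30 min; pH 7 buffer
Reagents that add atoms: none
Why: E1cB β-elimination of silanolate from the β-silyloxy ketone through the C5 enolate should give the 4-substituted cyclopentenone; no stereocenter is formed, and the short, cold exposure to the amidine base is meant to leave the doubly allylic γ-stereocenter untouched.

Step 3
Reactants: 6 (S)-4-(3,3-diethoxyprop-1-en-2-yl)cyclopent-2-en-1-one
Product: 7 (R)-{[4-(3,3-diethoxyprop-1-en-2-yl)cyclopent-1-en-1-yl]oxy}triethylsilane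
Conditions: Et3SiH (1.3 equiv), RhCl(PPh3)3 (1 mol %), THF, 50 °C
Reagents that add atoms: triethylsilane, CC[SiH](CC)CC
Why: Rhodium-catalysed 1,4-hydrosilylation of an enone with a monohydrosilane puts hydride on the β-carbon and silicon on oxygen, so it should give regiospecifically the enol ether on the side of the ring remote from the side chain (which deprotonation of the saturated ketone would not do selectively), without creating or disturbing a stereocenter.

Step 4
Reactants: 7 (R)-{[4-(3,3-diethoxyprop-1-en-2-yl)cyclopent-1-en-1-yl]oxy}triethylsilane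
Product: 9 (R)-5-(3,3-diethoxyprop-1-en-2-yl)-2-methylcyclohex-2-en-1-one, via chlorocyclopropyl silyl ether 8 (not isolated)
Conditions: CH3CHCl2 (3 equiv), n-BuLi (2.5 equiv, slow addition), Et2O, −40 → 0 °C; then crude 8, Et3N, MeOH, 65 °C
Reagents that add atoms: 1,1-dichloroethane, CC(Cl)Cl
Why: n-BuLi deprotonates 1,1-dichloroethane to 1,1-dichloroethyllithium, whose α-elimination delivers chloro(methyl)carbene to the electron-rich C1=C2 enol ether bond of 7 in a cheletropic [2+1] addition that closes the three-membered ring of 8. Methanolysis of the silyl ether then lets the cyclopropanol oxygen push out the endo chloride while the shared C1–C5 bond of the bicyclo[3.1.0]hexane breaks in a disrotatory two-electron electrocyclic opening (cyclopropyl to 2-oxyallyl cation), so the six-membered ring arises by enlargement of the five-membered ring and the new carbon with its methyl group sits between the carbonyl carbon and the former enol carbon. The closest known reaction type is the halocarbene ring expansion of cycloalkanone silyl enol ethers to 2-substituted cycloalk-2-enones, the carbocyclic counterpart of the Ciamician–Dennstedt rearrangement. No lasting stereocenter is created (the cyclopropane centers of 8 are destroyed again), and the existing one at the side-chain-bearing carbon is not enolizable and is two bonds from any reacting atom, so it should be carried through unchanged. The step needs regioselective insertion (fixed by the enol ether position from step 3), chemoselectivity for the enol ether over the exocyclic 1,1-disubstituted alkene (the former carries an oxygen donor, the latter is deactivated by the adjacent acetal carbon), and ring opening of 8 (favoured for the isomer with chlorine endo, which the smaller size of chlorine relative to methyl should favour in the addition, and assisted by the oxygen lone pair).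

Step 5
Reactants: 9 (R)-5-(3,3-diethoxyprop-1-en-2-yl)-2-methylcyclohex-2-en-1-one
Product: 10 (1R,5R)-5-(3,3-diethoxyprop-1-en-2-yl)-2-methylcyclohex-2-en-1-ol
Conditions: NaBH4, CeCl3·7H2O, EtOH, −40 °C
Reagents that add atoms: none
Why: Luche reduction (1,2-selective) with axial hydride delivery to the half-chair that carries the C5 substituent equatorially should give the equatorial alcohol, setting C1 cis to the side chain as in the reduction of carvone to cis-carveol.

Step 6
Reactants: 10 (1R,5R)-5-(3,3-diethoxyprop-1-en-2-yl)-2-methylcyclohex-2-en-1-ol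
Product: 11 (1R,2R,4S,6S)-4-(3,3-diethoxyprop-1-en-2-yl)-1-methyl-7-oxabicyclo[4.1.0]heptan-2-ol
Conditions: t-BuOOH (1.5 equiv, in decane), VO(acac)2 (3 mol %), CH2Cl2, 0 °C → rt
Reagents that add atoms: tert-butyl hydroperoxide, CC(C)(C)OO
Why: Hydroxyl-directed epoxidation of a cyclic allylic alcohol by the vanadium tert-butylperoxo complex delivers oxygen to the ring alkene on the face of the hydroxyl group, so both oxirane carbons should be set cis to the hydroxyl group and to the side chain while the exocyclic alkene, which is only bishomoallylic and electron-poor, is left.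

Step 7
Reactants: 11 (1R,2R,4S,6S)-4-(3,3-diethoxyprop-1-en-2-yl)-1-methyl-7-oxabicyclo[4.1.0]heptan-2-ol
Product: 12 (1S,4R,6S)-4-(3,3-diethoxyprop-1-en-2-yl)-1-methyl-7-oxabicyclo[4.1.0]heptan-2-one
Conditions: Dess–Martin periodinane, NaHCO3, CH2Cl2, 0 °C → rt
Reagents that add atoms: none
Why: Dess–Martin oxidation of the secondary alcohol under buffered conditions should give the cis-epoxy ketone without opening the oxirane or the acetal, and it removes the carbinol center that has served as the directing group.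

Step 8
Reactants: 12 (1S,4R,6S)-4-(3,3-diethoxyprop-1-en-2-yl)-1-methyl-7-oxabicyclo[4.1.0]heptan-2-one
Product: 14 (1S,3S,4S,6S)-4-(3,3-diethoxyprop-1-en-2-yl)-3-hydroxy-1-methyl-7-oxabicyclo[4.1.0]heptan-2-one, via potassium enolate 13 (not isolated)
Conditions: KN(SiMe3)2 (1.1 equiv), THF, −78 °C; 3-phenyl-2-(phenylsulfonyl)oxaziridine (1.3 equiv), −78 °C; NH4Cl (aq)
Reagents that add atoms: 3-phenyl-2-(phenylsulfonyl)oxaziridine, O=S(=O)(c1ccccc1)N1OC1c1ccccc1
Why: Enolate hydroxylation with an N-sulfonyloxaziridine: the ketone can enolize only toward C3 because C1 is quaternary, and the oxidant should approach the enolate on the face opposite both the adjacent C4 side chain and the oxirane oxygen, setting the C3 hydroxyl group trans to both.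

Step 9
Reactants: 14 (1S,3S,4S,6S)-4-(3,3-diethoxyprop-1-en-2-yl)-3-hydroxy-1-methyl-7-oxabicyclo[4.1.0]heptan-2-one
Product: 15 (1S,3S,4S,6S)-4-(3,3-diethoxyprop-1-en-2-yl)-1-methyl-2-oxo-7-oxabicyclo[4.1.0]heptan-3-yl (E)-2-methylbut-2-enoate
Conditions: tiglic acid (1.5 equiv), DCC (1.5 equiv), DMAP (0.3 equiv), CH2Cl2, 0 °C → rt
Reagents that add atoms: (E)-2-methylbut-2-enoic acid (tiglic acid), C/C=C(\C)C(=O)O
Why: Steglich esterification acylates the hindered α-hydroxy ketone with retention at C3, and carbodiimide activation avoids the vinylketene pathway by which the acid chloride and amine bases deconjugate tiglates; the E geometry of the acid is the stable one and is kept.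

Step 10
Reactants: 15 (1S,3S,4S,6S)-4-(3,3-diethoxyprop-1-en-2-yl)-1-methyl-2-oxo-7-oxabicyclo[4.1.0]heptan-3-yl (E)-2-methylbut-2-enoate
Product: 16 (1S,3S,4S,6S)-1-methyl-2-oxo-4-(3-oxoprop-1-en-2-yl)-7-oxabicyclo[4.1.0]heptan-3-yl (E)-2-methylbut-2-enoate
Conditions: PPTS (cat.), THF/H2O (4:1), 40 °C
Reagents that add atoms: water, O
Why: Acid-catalysed hydrolysis of the acetal of a 2-substituted acrolein proceeds through an allyl-stabilized oxocarbenium ion at a pH that the ester and the electron-poor α,β-epoxy ketone should tolerate, giving the enal.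

Step 11
Reactants: 16 (1S,3S,4S,6S)-1-methyl-2-oxo-4-(3-oxoprop-1-en-2-yl)-7-oxabicyclo[4.1.0]heptan-3-yl (E)-2-methylbut-2-enoate
Product: 17 (1S,3S,4S,6S)-4-(3-hydroxyhexa-1,5-dien-2-yl)-1-methyl-2-oxo-7-oxabicyclo[4.1.0]heptan-3-yl (E)-2-methylbut-2-enoate (both carbinol epimers)
Conditions: allylboronic acid pinacol ester (1.5 equiv), CH2Cl2, rt; aqueous work-up
Reagents that add atoms: allylboronic acid pinacol ester, C=CCB1OC(C)(C)C(C)(C)O1
Why: Uncatalysed allylboration through a six-membered chair transition state is selective for the aldehyde over the ring ketone and the ester; the new carbinol center is not controlled and need not be, because step 13 oxidizes it.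

Step 12
Reactants: 17 (1S,3S,4S,6S)-4-(3-hydroxyhexa-1,5-dien-2-yl)-1-methyl-2-oxo-7-oxabicyclo[4.1.0]heptan-3-yl (E)-2-methylbut-2-enoate
Product: 18 (1S,3S,4S,6S)-4-(3-hydroxy-6-methylhepta-1,5-dien-2-yl)-1-methyl-2-oxo-7-oxabicyclo[4.1.0]heptan-3-yl (E)-2-methylbut-2-enoate (both carbinol epimers)
Conditions: 2-methylbut-2-ene (co-solvent), second-generation Grubbs catalyst (5 mol %), CH2Cl2, 40 °C
Reagents that add atoms: 2-methylbut-2-ene, CC=C(C)C
Why: Olefin cross-metathesis of the monosubstituted alkene with 2-methylbut-2-ene should exchange the terminal methylene for an isopropylidene group, the 1,1-disubstituted alkene and the trisubstituted tiglate alkene being unreactive partners for the ruthenium carbene.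

Step 13
Reactants: 18 (1S,3S,4S,6S)-4-(3-hydroxy-6-methylhepta-1,5-dien-2-yl)-1-methyl-2-oxo-7-oxabicyclo[4.1.0]heptan-3-yl (E)-2-methylbut-2-enoate
Product: 19 (1S,3S,4S,6S)-1-methyl-4-(6-methyl-3-oxohepta-1,5-dien-2-yl)-2-oxo-7-oxabicyclo[4.1.0]heptan-3-yl (E)-2-methylbut-2-enoate
Conditions: Dess–Martin periodinane, NaHCO3, CH2Cl2, 0 °C; used directly
Reagents that add atoms: none
Why: Dess–Martin oxidation under bicarbonate buffer converts both carbinol epimers into the single β,γ-unsaturated ketone under conditions mild enough to leave the skipped double bond out of conjugation.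

Step 14
Reactants: 19 (1S,3S,4S,6S)-1-methyl-4-(6-methyl-3-oxohepta-1,5-dien-2-yl)-2-oxo-7-oxabicyclo[4.1.0]heptan-3-yl (E)-2-methylbut-2-enoate
Product: 20 (1S,3S,4S,6S)-4-[(4E)-6-hydroperoxy-6-methyl-3-oxohepta-1,4-dien-2-yl]-1-methyl-2-oxo-7-oxabicyclo[4.1.0]heptan-3-yl (E)-2-methylbut-2-enoate
Conditions: O2, tetraphenylporphyrin (cat.), white LED, CH2Cl2, −20 °C
Reagents that add atoms: dioxygen, O=O
Why: Schenck ene reaction of singlet oxygen with the only electron-rich alkene, the trisubstituted prenyl double bond: oxygen should bond to the dimethyl-substituted carbon while the doubly activated methylene hydrogen next to the ketone, on the disubstituted (cis) side of the alkene, is transferred, so that the double bond moves into conjugation with E geometry and the tertiary allylic hydroperoxide of the target results; no stereocenter is formed.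

**Compound list**

1 | (S)-4-[(tert-butyldimethylsilyl)oxy]cyclopent-2-en-1-one | O=C1C=C[C@@H](O[Si](C)(C)C(C)(C)C)C1 | starting material
2 | 2-bromo-3,3-diethoxyprop-1-ene (2-bromoacrolein diethyl acetal) | C=C(Br)C(OCC)OCC | starting material
3 | (3,3-diethoxyprop-1-en-2-yl)lithium | [Li]C(=C)C(OCC)OCC | intermediate
4 | lithium bis(3,3-diethoxyprop-1-en-2-yl)cuprate | [Li+].C=C([Cu-]C(=C)C(OCC)OCC)C(OCC)OCC | intermediate
5 | (3R,4S)-4-[(tert-butyldimethylsilyl)oxy]-3-(3,3-diethoxyprop-1-en-2-yl)cyclopentan-1-one (3,4-trans) | O=C1C[C@H](C(=C)C(OCC)OCC)[C@@H](O[Si](C)(C)C(C)(C)C)C1 | intermediate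
6 | (S)-4-(3,3-diethoxyprop-1-en-2-yl)cyclopent-2-en-1-one | O=C1C[C@H](C(=C)C(OCC)OCC)C=C1 | intermediate
7 | (R)-{[4-(3,3-diethoxyprop-1-en-2-yl)cyclopent-1-en-1-yl]oxy}triethylsilane | CC[Si](CC)(CC)OC1=CC[C@@H](C(=C)C(OCC)OCC)C1 | intermediate
8 | 6-chloro-3-(3,3-diethoxyprop-1-en-2-yl)-6-methyl-1-[(triethylsilyl)oxy]bicyclo[3.1.0]hexane (mixture of cyclopropane diastereomers, side-chain carbon as in 7) | CC[Si](CC)(CC)OC12C[C@H](C(=C)C(OCC)OCC)CC1C2(C)Cl | intermediate
9 | (R)-5-(3,3-diethoxyprop-1-en-2-yl)-2-methylcyclohex-2-en-1-one | O=C1C[C@H](C(=C)C(OCC)OCC)CC=C1C | intermediate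
10 | (1R,5R)-5-(3,3-diethoxyprop-1-en-2-yl)-2-methylcyclohex-2-en-1-ol (hydroxyl cis to side chain) | O[C@@H]1C[C@H](C(=C)C(OCC)OCC)CC=C1C | intermediate
11 | (1R,2R,4S,6S)-4-(3,3-diethoxyprop-1-en-2-yl)-1-methyl-7-oxabicyclo[4.1.0]heptan-2-ol (oxirane, hydroxyl and side chain all cis) | O[C@@H]1C[C@H](C(=C)C(OCC)OCC)C[C@@H]2O[C@]12C | intermediate
12 | (1S,4R,6S)-4-(3,3-diethoxyprop-1-en-2-yl)-1-methyl-7-oxabicyclo[4.1.0]heptan-2-one | O=C1C[C@H](C(=C)C(OCC)OCC)C[C@@H]2O[C@]12C | intermediate
13 | potassium C2–C3 enolate of 12 | [K+].[O-]C1=C[C@H](C(=C)C(OCC)OCC)C[C@@H]2O[C@]12C | intermediate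
14 | (1S,3S,4S,6S)-4-(3,3-diethoxyprop-1-en-2-yl)-3-hydroxy-1-methyl-7-oxabicyclo[4.1.0]heptan-2-one | O=C1[C@@H](O)[C@H](C(=C)C(OCC)OCC)C[C@@H]2O[C@]12C | intermediate
15 | (1S,3S,4S,6S)-4-(3,3-diethoxyprop-1-en-2-yl)-1-methyl-2-oxo-7-oxabicyclo[4.1.0]heptan-3-yl (E)-2-methylbut-2-enoate | O=C1[C@@H](OC(=O)/C(C)=C/C)[C@H](C(=C)C(OCC)OCC)C[C@@H]2O[C@]12C | intermediate
16 | (1S,3S,4S,6S)-1-methyl-2-oxo-4-(3-oxoprop-1-en-2-yl)-7-oxabicyclo[4.1.0]heptan-3-yl (E)-2-methylbut-2-enoate | O=C1[C@@H](OC(=O)/C(C)=C/C)[C@H](C(=C)C=O)C[C@@H]2O[C@]12C | intermediate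
17 | (1S,3S,4S,6S)-4-(3-hydroxyhexa-1,5-dien-2-yl)-1-methyl-2-oxo-7-oxabicyclo[4.1.0]heptan-3-yl (E)-2-methylbut-2-enoate (carbinol epimers) | O=C1[C@@H](OC(=O)/C(C)=C/C)[C@H](C(=C)C(O)CC=C)C[C@@H]2O[C@]12C | intermediate
18 | (1S,3S,4S,6S)-4-(3-hydroxy-6-methylhepta-1,5-dien-2-yl)-1-methyl-2-oxo-7-oxabicyclo[4.1.0]heptan-3-yl (E)-2-methylbut-2-enoate (carbinol epimers) | O=C1[C@@H](OC(=O)/C(C)=C/C)[C@H](C(=C)C(O)CC=C(C)C)C[C@@H]2O[C@]12C | intermediate
19 | (1S,3S,4S,6S)-1-methyl-4-(6-methyl-3-oxohepta-1,5-dien-2-yl)-2-oxo-7-oxabicyclo[4.1.0]heptan-3-yl (E)-2-methylbut-2-enoate | O=C1[C@@H](OC(=O)/C(C)=C/C)[C@H](C(=C)C(=O)CC=C(C)C)C[C@@H]2O[C@]12C | intermediate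
20 | (1S,3S,4S,6S)-4-[(4E)-6-hydroperoxy-6-methyl-3-oxohepta-1,4-dien-2-yl]-1-methyl-2-oxo-7-oxabicyclo[4.1.0]heptan-3-yl (E)-2-methylbut-2-enoate | O=C1[C@@H](OC(=O)/C(C)=C/C)[C@H](C(=C)C(=O)/C=C/C(C)(C)OO)C[C@@H]2O[C@]12C | target

**Step count and risks**

Total step count: 14. Longest linear sequence: 14 steps (1 → 20).

Steps most likely to fail:

1. Step 14. What may go wrong: the ene reaction may take its hydrogen from a terminal methyl group instead of the α-keto methylene (wrong regiochemistry, giving the secondary allylic hydroperoxide), and prolonged irradiation may slowly oxidize the tiglate. The fallback sets out from 16 and returns at 20. CH2=CHMgBr (THF, −78 °C) should add to the aldehyde of 16 to give the divinyl carbinol (1S,3S,4S,6S)-4-(3-hydroxypenta-1,4-dien-2-yl)-1-methyl-2-oxo-7-oxabicyclo[4.1.0]heptan-3-yl (E)-2-methylbut-2-enoate F1, and Dess–Martin oxidation gives the cross-conjugated dienone, the 3-oxopenta-1,4-dien-2-yl analogue F2. Separately, photooxygenation of 2-methylbut-2-ene provides 2-methylbut-3-en-2-yl hydroperoxide F3, which is purified on this simple compound and capped with 2-methoxypropene (PPTS) as the peroxyketal 3-[(2-methoxypropan-2-yl)peroxy]-3-methylbut-1-ene F4. Cross-metathesis of F2 with F4 (second-generation Hoveyda–Grubbs catalyst, CH2Cl2, 40 °C) places the peroxide carbon unambiguously and should give the protected hydroperoxide, the peroxyketal of 20, F5. AcOH/THF/H2O then releases 20.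

2. Step 4. What may go wrong: the cyclopropane diastereomer with exo chlorine may fail to ionize, the carbene may undergo 1,2-hydrogen shift faster than it adds, or it may also cyclopropanate the exocyclic alkene. The fallback sets out from 7 and returns at 9, still by enlargement of the five-membered ring, but with the methyl group introduced by cross-coupling. Dibromocarbene (CHBr3, KOt-Bu, pentane, −20 °C) should give 6,6-dibromo-3-(3,3-diethoxyprop-1-en-2-yl)-1-[(triethylsilyl)oxy]bicyclo[3.1.0]hexane F6, in which one bromine is endo whichever face is attacked. Et3N/MeOH at 65 °C opens it to (R)-2-bromo-5-(3,3-diethoxyprop-1-en-2-yl)cyclohex-2-en-1-one F7. Stille methylation (Me4Sn, Pd2(dba)3, AsPh3, CuI, NMP, 60 °C) then gives 9.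

3. Step 8. What may go wrong: poor facial selectivity, incomplete conversion through condensation of the enolate with the sulfonimine by-product, or epimerization of the α-hydroxy ketone while it is still an alkoxide. The fallback sets out from 12 and returns at 14 by a Rubottom oxidation under neutral conditions. LiN(i-Pr)2 and Me3SiCl (THF, −78 °C) give the enol silane 4-(3,3-diethoxyprop-1-en-2-yl)-1-methyl-2-[(trimethylsilyl)oxy]-7-oxabicyclo[4.1.0]hept-2-ene F8. Dimethyldioxirane (acetone, −40 °C) should epoxidize it on the face away from the side chain and the oxirane, and silyl migration gives (1S,3S,4S,6S)-4-(3,3-diethoxyprop-1-en-2-yl)-1-methyl-3-[(trimethylsilyl)oxy]-7-oxabicyclo[4.1.0]heptan-2-one F9. Aqueous citric acid work-up converts F9 into 14.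

Further compounds
F1 | step 14 | (1S,3S,4S,6S)-4-(3-hydroxypenta-1,4-dien-2-yl)-1-methyl-2-oxo-7-oxabicyclo[4.1.0]heptan-3-yl (E)-2-methylbut-2-enoate | O=C1[C@@H](OC(=O)/C(C)=C/C)[C@H](C(=C)C(O)C=C)C[C@@H]2O[C@]12C
F2 | step 14 | (1S,3S,4S,6S)-1-methyl-2-oxo-4-(3-oxopenta-1,4-dien-2-yl)-7-oxabicyclo[4.1.0]heptan-3-yl (E)-2-methylbut-2-enoate | O=C1[C@@H](OC(=O)/C(C)=C/C)[C@H](C(=C)C(=O)C=C)C[C@@H]2O[C@]12C
F3 | step 14 | 2-methylbut-3-en-2-yl hydroperoxide | C=CC(C)(C)OO
F4 | step 14 | 3-[(2-methoxypropan-2-yl)peroxy]-3-methylbut-1-ene | C=CC(C)(C)OOC(C)(C)OC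
F5 | step 14 | (1S,3S,4S,6S)-4-{(4E)-6-[(2-methoxypropan-2-yl)peroxy]-6-methyl-3-oxohepta-1,4-dien-2-yl}-1-methyl-2-oxo-7-oxabicyclo[4.1.0]heptan-3-yl (E)-2-methylbut-2-enoate | O=C1[C@@H](OC(=O)/C(C)=C/C)[C@H](C(=C)C(=O)/C=C/C(C)(C)OOC(C)(C)OC)C[C@@H]2O[C@]12C
F6 | step 4 | 6,6-dibromo-3-(3,3-diethoxyprop-1-en-2-yl)-1-[(triethylsilyl)oxy]bicyclo[3.1.0]hexane | CC[Si](CC)(CC)OC12C[C@H](C(=C)C(OCC)OCC)CC1C2(Br)Br
F7 | step 4 | (R)-2-bromo-5-(3,3-diethoxyprop-1-en-2-yl)cyclohex-2-en-1-one | O=C1C[C@H](C(=C)C(OCC)OCC)CC=C1Br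
F8 | step 8 | 4-(3,3-diethoxyprop-1-en-2-yl)-1-methyl-2-[(trimethylsilyl)oxy]-7-oxabicyclo[4.1.0]hept-2-ene (configuration as in 12) | C[Si](C)(C)OC1=C[C@H](C(=C)C(OCC)OCC)C[C@@H]2O[C@]12C
F9 | step 8 | (1S,3S,4S,6S)-4-(3,3-diethoxyprop-1-en-2-yl)-1-methyl-3-[(trimethylsilyl)oxy]-7-oxabicyclo[4.1.0]heptan-2-one | O=C1[C@@H](O[Si](C)(C)C)[C@H](C(=C)C(OCC)OCC)C[C@@H]2O[C@]12C
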